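Assumption: 3,5-bis(benzyloxy)phenol (5), 3,4-bis(benzyloxy)benzoic acid (10) and 4-(benzyloxy)benzoic acid (19) are taken as purchased; they are the benzyl ethers of phloroglucinol, 3,4-dihydroxybenzoic acid and 4-hydroxybenzoic acid.
Assumption: the facial preference of IpcBH2 towards a 2-aryl-4H-chromene is taken to be the one known for 1-arylcycloalkenes, to which the enol ether is topologically equivalent.

## The problem

Compound 31 is a linear B-type proanthocyanidin tetramer, epicatechin-(4β→6)-epiafzelechin-(4β→8)-epicatechin-(4β→6)-epicatechin (units 1 to 4 from the top, rings A, B and C in each). Three C(sp3)–C(sp2) bonds join C4 of an upper unit to ring A of the next, and two of them end on C6, the carbon para to O1 and flanked by two oxygenated carbons, although ring A of a flavan takes electrophiles preferentially at C8. There are eleven stereocentres: C2 and C3 of every unit (2,3-cis) and three C4 centres (all 3,4-trans). The C4 centres need no outside control, because a nucleophile enters a C4 cation anti to the 3-oxygen and the 2-aryl group. C2 and C3 control nothing outside their own ring, so a unit that is not taken from the chiral pool needs a chiral reagent; epicatechin supplies units 1 and 3, but unit 2 (epiafzelechin) has no practical source. The interflavan bonds ionise in acid and the free polyphenol is oxidised in air and base, so the phenols must stay masked until a neutral final deprotection. The feature that admits a carbonyl coupling is that C2 and C3 of ring C in unit 4 (and equally in unit 2) both bear oxygen while C4 is a methylene. C2 can therefore be the carbonyl carbon of an aryl ester on O1 and C3 an aldehyde carbon on a CH2 at C4a, on a ring A that is a fully substituted phloroglucinol with the upper unit fixed para to O1.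

## Retrosynthesis

31 from 30. All seventeen protecting groups of 30 are benzyl ethers and its three ring A caps (C8 of units 1, 2 and 4) are bromine atoms. One hydrogenolysis removes both kinds, so no orthogonal deprotection is needed.

30 from 29 and 18. The C4(unit 2)–C8(unit 3) bond is cut. It is the only interflavan bond that follows the innate C8 preference, so it can be left to the end; cutting a 4→6 bond late would make a cation choose between several open C6-type carbons. The cut gives two dimers of equal size: 29 (units 1–2, a 2-ethoxyethoxy leaving group on C4 of unit 2) and 18 (units 3–4, C8 of unit 3 open). The forward reaction must give 4β and must find C8 of unit 3; bromine on every other C8 takes care of the second demand.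

29 from 28 from 27. These are functional-group changes. The leaving group is put on the only ring C methylene by hydride abstraction, and C8 of unit 1 is capped so that the electrophile cannot condense with itself.

18 from 17, 16 and 14; 27 from 26, 25 and 23. The 2,3-cis alcohols come from flavan-3-ones by hydride attack opposite the 2-aryl group. The ketones come from the 2,3-trans alcohols 16 and 25, and these from syn addition of H and B to C2=C3 of the 2-aryl-4H-chromenes 14 and 23 (boranes 15 and 24). No direct syn hydration to the cis alcohol exists; the oxidation–reduction detour costs two steps but is the established catechin-to-epicatechin conversion. The forward hydroboration must choose the alkene face under reagent control.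

14 from 13, and 23 from 22. The C2=C3 bond is cut into two carbonyl groups: an aryl ester on O1 and an arylacetaldehyde on C4a. The neighbouring cuts are weaker: closing O1–C2 needs C2 and C3 set on an open 1,3-diarylpropane chain first, and closing C4–C4a gives no handle for the 4→6 regiochemistry. The precursor has one ring less and carries only an ester and an aldehyde. Since both carbons are carbonyl carbons, the forward step must be a reductive coupling that prefers ring closure to dimerisation.

13 from 12, and 12 from 9 and 10; 22 from 21, and 21 from 9 and 19. The aldehyde is the cleaved terminal alkene of an allyl group, and the esters come from acylation of one phenol with acid chlorides 11 and 20. Units 4 and 2 thus diverge from the common phenol 9, and the epiafzelechin B ring comes from 19.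

9 from 4 and 8. The future 4→6 bond is cut between C4 of the flavan and the arene. Arene 8 has a single unsubstituted carbon, para to its hydroxyl, so the connectivity is fixed by construction. The forward reaction needs 4β (anti attack) and a rate that beats self-condensation of 4.

8 from 7, 6 and 5; 4 from 3, 2 and 1. The arene is made by O-allylation, Claisen rearrangement and ortho-bromination of 5. The electrophile is made from 1 by phenol benzylation, C4 oxidation and 3-O-benzylation.

## Roads not taken

Alternative 1: The cut is the C4(unit 1)–C6(unit 2) bond, made intramolecular. O3 of unit 1 and O5 of unit 2 are first joined through a nine-carbon diacid diester. A silyl triflate then ionises a C4 methoxy group on unit 1, and the cation closes a 15-membered ring onto C6 to give A1.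
- Merits: the tether settles C6 against C8 by geometry, both flavan units are used ready-made so no stereocentre is created, and 4β follows from anti attack.
- Weak points for this target: O5 of unit 2 must be the only free phenol of ring A, which is itself a regiochemical task on a phloroglucinol ring. Unit 2 must be bought in small amounts or made in about eight steps. The tether must be cut and C4 of unit 2 activated before the chain can grow, and the lower 4→6 bond needs the whole sequence again.
- Comparison: in stereochemical security this road is better, since the chosen plan must create C2 and C3 of units 2 and 4 under reagent control. The chosen plan sets against it a nucleophile (8) with one open carbon in place of a macrocyclisation, one phenol (9) serving both 4→6 bonds, and an epiafzelechin unit drawn from 19.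

Alternative 2: The cut runs through ring C of unit 2 at C3–C4 and O1–C2. A chiral binaphthyl-derived phosphoric acid ionises a carbinol at the future C4 that already bears ring A of unit 2 (unit 1 on C6) and C8 of unit 3. The ortho-quinone methide so formed adds a Z-configured styryl boron partner carrying the B ring of unit 2 in a [4+2] sense to give A2, with boron on C3.
- Merits: it is the most convergent of the four plans. It forms two bonds, a ring and three stereocentres at once, joins the two halves while unit 2 is built, and gives 2,3-cis directly from the Z alkene.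
- Weak points: three new centres must be controlled by an ion-paired catalyst on a quinone methide flanked by two flavan units. An alkenyl boron compound is a poor partner for such a heterodiene. The Brønsted acid can reopen the C4–C6 bond of unit 1. The carbinol still needs unit 1 para to O1, the problem that 8 solves. A2 has a C4 methylene in unit 3, so the lower 4→6 bond would have to be made on a trimer against the C8 preference.
- Comparison: if the cycloaddition worked it would be shorter for units 1–3, and this is conceded. The chosen plan sets against it that every stereocentre comes from a reaction type with close analogy and that both 4→6 bonds are made early on small fragments.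

Alternative 3: The cut is C4–C4a of unit 2 together with C4(unit 2)–C8(unit 3). C2 and C3 of unit 2 come from a sugar-derived chain whose C4 is an aldehyde and whose C2 oxygen is already the aryl ether O1 to ring A (unit 1 on C6). A silyl triflate makes ring A attack the aldehyde, the benzylic carbinol ionises again and is taken up by C8 of 2, giving A3.
- Merits: C2 and C3 of unit 2 come from the chiral pool, which is more secure than a reagent-controlled hydroboration. The central bond forms in the same operation at the naturally preferred C8 of a nucleophile that can be used in excess. Ring A of unit 2 is symmetric about the O1–C6 axis, so ring closure has no regiochemical choice.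
- Weak points: the C2 aryl ether must be made by substitution at a benzylic secondary carbon with a hindered phenol, and it can ionise under the Lewis acid that drives the cascade. Tailoring the sugar chain costs many steps. A3 again leaves the lower 4→6 bond to be made on a trimer.
- Comparison: for the absolute configuration of unit 2 and for the central bond this road is at least as good. The chosen plan sets against it that C2 is formed under neutral conditions, that one early reaction (step 7) settles both 4→6 bonds, and that the end game joins two dimers.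

Key step: step 10

## Steps

Step 1
Reactants: 1 (−)-epicatechin
Product: 2 5,7,3',4'-tetra-O-benzyl-(−)-epicatechin
Conditions: BnBr (4.4 equiv), K2CO3, DMF, 0 °C → rt
Reagents that add atoms: benzyl bromide, BrCc1ccccc1
Why: Williamson etherification of the four phenols; the secondary 3-hydroxyl is not deprotonated by K2CO3 and stays free, and the mild base at room temperature leaves C2 untouched.

Step 2
Reactants: 2 5,7,3',4'-tetra-O-benzyl-(−)-epicatechin
Product: 3 5,7,3',4'-tetra-O-benzyl-4β-(2-ethoxyethoxy)epicatechin (3,4-trans with a free 3-hydroxyl)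
Conditions: DDQ (2 equiv), 2-ethoxyethanol (10 equiv), CH2Cl2, rt
Reagents that add atoms: 2-ethoxyethanol, CCOCCO
Why: Oxidative benzylic etherification: DDQ abstracts hydride from the electron-rich benzylic C4 and the alcohol traps the cation anti to the 3-hydroxyl and 2-aryl group. The C4 configuration is of no consequence because the centre is ionised again in step 7.

Step 3
Reactants: 3 5,7,3',4'-tetra-O-benzyl-4β-(2-ethoxyethoxy)epicatechin
Product: 4 3,5,7,3',4'-penta-O-benzyl-4β-(2-ethoxyethoxy)epicatechin
Conditions: NaH (1.5 equiv), BnBr (1.5 equiv), n-Bu4NI (cat.), DMF, 0 °C → rt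
Reagents that add atoms: benzyl bromide, BrCc1ccccc1
Why: Williamson benzylation of the secondary alkoxide; O3 of units 1 and 3 is thereby masked against the acylation, oxidation and hydride steps that follow and is freed with the other benzyl groups at the end.

Step 4
Reactants: 5 3,5-bis(benzyloxy)phenol
Product: 6 1-(allyloxy)-3,5-bis(benzyloxy)benzene
Conditions: allyl bromide (1.3 equiv), K2CO3, acetone, reflux
Reagents that add atoms: allyl bromide, C=CCBr
Why: Williamson O-allylation of the only free phenol.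

Step 5
Reactants: 6 1-(allyloxy)-3,5-bis(benzyloxy)benzene
Product: 7 2-allyl-3,5-bis(benzyloxy)phenol
Conditions: N,N-diethylaniline, 190 °C, Ar
Reagents that add atoms: none
Why: Aromatic Claisen rearrangement ([3,3] shift, then tautomerisation); the two ortho carbons are equivalent, so one phenol results, and benzyl aryl ethers are stable at this temperature.

Step 6
Reactants: 7 2-allyl-3,5-bis(benzyloxy)phenol
Product: 8 2-allyl-3,5-bis(benzyloxy)-6-bromophenol
Conditions: NBS (1.0 equiv), i-Pr2NH (0.1 equiv), CH2Cl2, −78 °C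
Reagents that add atoms: N-bromosuccinimide, O=C1CCC(=O)N1Br
Why: Amine-mediated ortho-bromination of a phenol (bromine delivered from the hydrogen-bonded N-bromoamine). The remaining ortho carbon is also the less hindered one, as C8 is in 5,7-dibenzyloxyflavans, and its bromination leaves the carbon para to the hydroxyl as the only open ring position.

Step 7
Reactants: 4 3,5,7,3',4'-penta-O-benzyl-4β-(2-ethoxyethoxy)epicatechin; 8 2-allyl-3,5-bis(benzyloxy)-6-bromophenol (3 equiv)
Product: 9 4β-[3-allyl-2,6-bis(benzyloxy)-5-bromo-4-hydroxyphenyl]-3,5,7,3',4'-penta-O-benzylepicatechin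
Conditions: Me3SiOTf (0.3 equiv), CH2Cl2, −78 → −40 °C, 4 added slowly to 8; Et3N quench
Reagents that add atoms: none
Why: Friedel–Crafts alkylation through the C4 benzylic cation (SN1); attack anti to the 3-benzyloxy and 2-aryl groups gives 4β, and the only unsubstituted carbon of 8 lies para to its hydroxyl, so the 4→6 connectivity is fixed. Slow addition of 4 to excess 8 keeps C8 of a second molecule of 4 from competing, as in couplings of halogen-capped flavan nucleophiles at C6.

Step 8
Reactants: 9 4β-[3-allyl-2,6-bis(benzyloxy)-5-bromo-4-hydroxyphenyl]-3,5,7,3',4'-penta-O-benzylepicatechin; 10 3,4-bis(benzyloxy)benzoic acid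
Product: 12 3,4-bis(benzyloxy)benzoate of phenol 9, via 3,4-bis(benzyloxy)benzoyl chloride 11 (not isolated)
Conditions: 10, (COCl)2, DMF (cat.), CH2Cl2, rt; evaporate; then 9, Et3N, DMAP (cat.), CH2Cl2, 0 °C → rt
Reagents that add atoms: none
Why: Acid chloride formation followed by DMAP-catalysed acylation; the acylpyridinium ion is reactive enough for a phenol flanked by bromine and an allyl group, and there is no other free hydroxyl.

Step 9
Reactants: 12 3,4-bis(benzyloxy)benzoate of phenol 9
Product: 13 4β-{2,6-bis(benzyloxy)-4-[3,4-bis(benzyloxy)benzoyloxy]-3-bromo-5-(2-oxoethyl)phenyl}-3,5,7,3',4'-penta-O-benzylepicatechin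
Conditions: OsO4 (2 mol %), NaIO4 (4 equiv), 2,6-lutidine, dioxane/H2O, rt
Reagents that add atoms: osmium tetroxide (catalytic oxygen carrier), O=[Os](=O)(=O)=O; sodium periodate (terminal source of the aldehyde oxygen), [Na+].[O-]I(=O)(=O)=O
Why: Lemieux–Johnson cleavage of the terminal alkene, preferred to ozonolysis because ozone attacks polyalkoxyarenes; lutidine suppresses over-oxidation, and the arylacetaldehyde is used at once.

Step 10
Reactants: 13 4β-{2,6-bis(benzyloxy)-4-[3,4-bis(benzyloxy)benzoyloxy]-3-bromo-5-(2-oxoethyl)phenyl}-3,5,7,3',4'-penta-O-benzylepicatechin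
Product: 14 3,5,7,3',4'-penta-O-benzylepicatechin-(4β→6)-[5,7-bis(benzyloxy)-2-(3,4-bis(benzyloxy)phenyl)-8-bromo-4H-chromene]
Conditions: TiCl3 (10 equiv), Zn dust (20 equiv), DME, reflux 2 h; then 13 by syringe pump over 12 h (final ≤2 mM), reflux; 10% aq K2CO3, Celite, basic alumina
Reagents that add atoms: none
Why: Zinc reduces TiCl3 to low-valent titanium, which transfers an electron to the aldehyde of 13 and gives a titanium-bound ketyl. The ketyl carbon (future C3) adds to the neighbouring aryl ester carbonyl (future C2), and the titanium diolate so formed loses both oxygens to the metal, leaving the C2=C3 enol ether. The closest known reaction type is the low-valent titanium oxo-ester cyclisation of 2-acyloxyaryl ketones to benzofurans and of keto esters to cyclic enol ethers; here the carbonyl partner is an aldehyde and the ring is one atom larger. Ring C of unit 4 closes in the 6-exo-trig mode, the ester C=O being exocyclic to the forming ring, and the ortho placement of the two arms on ring A favours it. No stereocentre is formed, C4 is a methylene that cannot epimerise, and the centres of unit 3 are remote. The step needs ring closure to beat bimolecular pinacol coupling, which slow addition at high dilution secures, and it needs the aryl bromide and benzyl ethers to survive, as they do in McMurry couplings of bromobenzophenones. The enol ether is acid-labile, hence the carbonate work-up and immediate use.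

Step 11
Reactants: 14 3,5,7,3',4'-penta-O-benzylepicatechin-(4β→6)-[5,7-bis(benzyloxy)-2-(3,4-bis(benzyloxy)phenyl)-8-bromo-4H-chromene]
Product: 16 3,5,7,3',4'-penta-O-benzylepicatechin-(4β→6)-8-bromo-5,7,3',4'-tetra-O-benzyl-(2R,3S)-catechin (2,3-trans), via C3-isopinocampheylboryl adduct 15 (not isolated)
Conditions: IpcBH2 [from (+)-α-pinene, 2.5 equiv, preformed in Et2O], THF, −25 → 0 °C; then NaOH, H2O2, 0 °C → rt
Reagents that add atoms: hydrogen peroxide (oxygen of the new hydroxyl), OO
Why: Asymmetric hydroboration–oxidation: boron goes to C3, the β-carbon of the enol ether, syn addition and retentive oxidation give 2,3-trans. The face is chosen by the reagent, whose (+)-α-pinene-derived enantiomer turns 1-arylcycloalkenes into (1S,2R)-trans-2-arylcycloalkanols, the spatial counterpart of 2R,3S here; unit 3 is too remote to interfere.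

Step 12
Reactants: 16 3,5,7,3',4'-penta-O-benzylepicatechin-(4β→6)-8-bromo-5,7,3',4'-tetra-O-benzyl-(2R,3S)-catechin
Product: 17 3,5,7,3',4'-penta-O-benzylepicatechin-(4β→6)-(2R)-8-bromo-5,7,3',4'-tetrakis(benzyloxy)flavan-3-one
Conditions: Dess–Martin periodinane (1.5 equiv), wet CH2Cl2, rt
Reagents that add atoms: none
Why: Dess–Martin oxidation of the only free alcohol; the near-neutral conditions are those under which benzylated catechin gives its 3-ketone without loss of C2.

Step 13
Reactants: 17 3,5,7,3',4'-penta-O-benzylepicatechin-(4β→6)-(2R)-8-bromo-5,7,3',4'-tetrakis(benzyloxy)flavan-3-one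
Product: 18 3,5,7,3',4'-penta-O-benzylepicatechin-(4β→6)-8-bromo-5,7,3',4'-tetra-O-benzylepicatechin (units 3–4 with a free 3-hydroxyl on unit 4)
Conditions: LiBH(sec-Bu)3 (2 equiv), LiBr, THF, −78 °C; then NaOH, H2O2, 0 °C
Reagents that add atoms: none
Why: Diastereoselective ketone reduction: the bulky hydride enters opposite the 2-aryl group and gives the 2,3-cis alcohol (2R,3R), the known conversion of the catechin series into the epicatechin series; C2 is kept at −78 °C.

Step 14
Reactants: 9 4β-[3-allyl-2,6-bis(benzyloxy)-5-bromo-4-hydroxyphenyl]-3,5,7,3',4'-penta-O-benzylepicatechin; 19 4-(benzyloxy)benzoic acid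
Product: 21 4-(benzyloxy)benzoate of phenol 9, via 4-(benzyloxy)benzoyl chloride 20 (not isolated)
Conditions: 19, (COCl)2, DMF (cat.), CH2Cl2, rt; evaporate; then 9, Et3N, DMAP (cat.), CH2Cl2, 0 °C → rt
Reagents that add atoms: none
Why: Same DMAP-catalysed acylation as step 8; the benzoate now carries the B ring of the epiafzelechin unit 2.

Step 15
Reactants: 21 4-(benzyloxy)benzoate of phenol 9
Product: 22 4β-{2,6-bis(benzyloxy)-4-[4-(benzyloxy)benzoyloxy]-3-bromo-5-(2-oxoethyl)phenyl}-3,5,7,3',4'-penta-O-benzylepicatechin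
Conditions: OsO4 (2 mol %), NaIO4 (4 equiv), 2,6-lutidine, dioxane/H2O, rt
Reagents that add atoms: osmium tetroxide (catalytic oxygen carrier), O=[Os](=O)(=O)=O; sodium periodate (terminal source of the aldehyde oxygen), [Na+].[O-]I(=O)(=O)=O
Why: Lemieux–Johnson cleavage as in step 9.

Step 16
Reactants: 22 4β-{2,6-bis(benzyloxy)-4-[4-(benzyloxy)benzoyloxy]-3-bromo-5-(2-oxoethyl)phenyl}-3,5,7,3',4'-penta-O-benzylepicatechin
Product: 23 3,5,7,3',4'-penta-O-benzylepicatechin-(4β→6)-[5,7-bis(benzyloxy)-2-(4-(benzyloxy)phenyl)-8-bromo-4H-chromene]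
Conditions: TiCl3 (10 equiv), Zn dust (20 equiv), DME, reflux; 22 by syringe pump over 12 h (final ≤2 mM); 10% aq K2CO3, Celite, basic alumina
Reagents that add atoms: none
Why: The low-valent titanium ester–aldehyde cyclisation of step 10 applied to the 4-benzyloxybenzoate; ring C of unit 2 closes 6-exo-trig at C2–C3 and no stereocentre is formed.

Step 17
Reactants: 23 3,5,7,3',4'-penta-O-benzylepicatechin-(4β→6)-[5,7-bis(benzyloxy)-2-(4-(benzyloxy)phenyl)-8-bromo-4H-chromene]
Product: 25 3,5,7,3',4'-penta-O-benzylepicatechin-(4β→6)-8-bromo-5,7,4'-tri-O-benzyl-(2R,3S)-afzelechin (2,3-trans), via C3-isopinocampheylboryl adduct 24 (not isolated)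
Conditions: IpcBH2 [from (+)-α-pinene, 2.5 equiv, preformed in Et2O], THF, −25 → 0 °C; then NaOH, H2O2, 0 °C → rt
Reagents that add atoms: hydrogen peroxide (oxygen of the new hydroxyl), OO
Why: Asymmetric hydroboration–oxidation as in step 11; boron to C3, syn addition, and the same reagent enantiomer sets 2R,3S.

Step 18
Reactants: 25 3,5,7,3',4'-penta-O-benzylepicatechin-(4β→6)-8-bromo-5,7,4'-tri-O-benzyl-(2R,3S)-afzelechin
Product: 26 3,5,7,3',4'-penta-O-benzylepicatechin-(4β→6)-(2R)-8-bromo-5,7,4'-tris(benzyloxy)flavan-3-one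
Conditions: Dess–Martin periodinane (1.5 equiv), wet CH2Cl2, rt
Reagents that add atoms: none
Why: Dess–Martin oxidation as in step 12.

Step 19
Reactants: 26 3,5,7,3',4'-penta-O-benzylepicatechin-(4β→6)-(2R)-8-bromo-5,7,4'-tris(benzyloxy)flavan-3-one
Product: 27 3,5,7,3',4'-penta-O-benzylepicatechin-(4β→6)-8-bromo-5,7,4'-tri-O-benzylepiafzelechin (units 1–2 with a free 3-hydroxyl on unit 2)
Conditions: LiBH(sec-Bu)3 (2 equiv), LiBr, THF, −78 °C; then NaOH, H2O2, 0 °C
Reagents that add atoms: none
Why: Hydride delivery opposite the 2-aryl group as in step 13 gives the 2,3-cis alcohol (2R,3R).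

Step 20
Reactants: 27 3,5,7,3',4'-penta-O-benzylepicatechin-(4β→6)-8-bromo-5,7,4'-tri-O-benzylepiafzelechin
Product: 28 8-bromo-3,5,7,3',4'-penta-O-benzylepicatechin-(4β→6)-8-bromo-5,7,4'-tri-O-benzylepiafzelechin
Conditions: NBS (1.05 equiv), CH2Cl2, −78 → −30 °C
Reagents that add atoms: N-bromosuccinimide, O=C1CCC(=O)N1Br
Why: Electrophilic aromatic bromination at C8 of unit 1, the most nucleophilic open carbon (the known site for 5,7-dibenzyloxyflavans). The cap prevents the later electrophile from condensing with itself and is removed in step 23.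

Step 21
Reactants: 28 8-bromo-3,5,7,3',4'-penta-O-benzylepicatechin-(4β→6)-8-bromo-5,7,4'-tri-O-benzylepiafzelechin
Product: 29 8-bromo-3,5,7,3',4'-penta-O-benzylepicatechin-(4β→6)-8-bromo-5,7,4'-tri-O-benzyl-4β-(2-ethoxyethoxy)epiafzelechin
Conditions: DDQ (2.5 equiv), 2-ethoxyethanol (10 equiv), CH2Cl2, rt
Reagents that add atoms: 2-ethoxyethanol, CCOCCO
Why: Oxidative benzylic etherification as in step 2, the established route from benzylated dimers to dimeric electrophiles. The ring C methylene of unit 2 is the only unhindered doubly activated C–H, while the interflavan methine is shielded by its two ortho substituents.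

Step 22
Reactants: 29 8-bromo-3,5,7,3',4'-penta-O-benzylepicatechin-(4β→6)-8-bromo-5,7,4'-tri-O-benzyl-4β-(2-ethoxyethoxy)epiafzelechin; 18 3,5,7,3',4'-penta-O-benzylepicatechin-(4β→6)-8-bromo-5,7,3',4'-tetra-O-benzylepicatechin (1.5 equiv)
Product: 30 heptadeca-O-benzyl-tribromo tetramer (C8 bromine on every unit except unit 3 plus a free 3-hydroxyl on the epiafzelechin unit as well as on the terminal epicatechin unit)
Conditions: Me3SiOTf (0.5 equiv), CH2Cl2, −78 → −30 °C, 29 added slowly to 18; Et3N quench
Reagents that add atoms: none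
Why: Friedel–Crafts alkylation through the C4 cation of unit 2 (SN1), as in block couplings of halogen-capped catechin oligomers. Anti attack gives 4β, and C8 of unit 3 is the most nucleophilic open carbon because every other C8 bears bromine.

Step 23
Reactants: 30 heptadeca-O-benzyl-tribromo tetramer
Product: 31 epicatechin-(4β→6)-epiafzelechin-(4β→8)-epicatechin-(4β→6)-epicatechin (CNP0103636.1)
Conditions: H2 (1 atm), Pd(OH)2/C, Et3N (3.3 equiv), THF/MeOH/H2O, rt; filtration under Ar, Sephadex LH-20
Reagents that add atoms: none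
Why: Hydrogenolysis of all benzyl ethers with hydrodebromination of the three aryl bromides on palladium; Et3N takes up the HBr so the acid-labile interflavan bonds are not exposed, and no stereocentre is touched.

## Compound list

1 | (−)-epicatechin, (2R,3R)-2-(3,4-dihydroxyphenyl)chroman-3,5,7-triol | O[C@@H]1Cc2c(O)cc(O)cc2O[C@@H]1c1ccc(O)c(O)c1 | starting material
2 | 5,7,3',4'-tetra-O-benzyl-(−)-epicatechin | c1c(OCc9ccccc9)cc(OCc9ccccc9)c4c1O[C@H](c3ccc(OCc9ccccc9)c(OCc9ccccc9)c3)[C@H](O)C4 | intermediate
3 | 5,7,3',4'-tetra-O-benzyl-4β-(2-ethoxyethoxy)epicatechin | c1c(OCc9ccccc9)cc(OCc9ccccc9)c4c1O[C@H](c3ccc(OCc9ccccc9)c(OCc9ccccc9)c3)[C@H](O)[C@H]4OCCOCC | intermediate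
4 | 3,5,7,3',4'-penta-O-benzyl-4β-(2-ethoxyethoxy)epicatechin | c1c(OCc9ccccc9)cc(OCc9ccccc9)c4c1O[C@H](c3ccc(OCc9ccccc9)c(OCc9ccccc9)c3)[C@H](OCc9ccccc9)[C@H]4OCCOCC | intermediate
5 | 3,5-bis(benzyloxy)phenol | Oc1cc(OCc2ccccc2)cc(OCc2ccccc2)c1 | starting material
6 | 1-(allyloxy)-3,5-bis(benzyloxy)benzene | C=CCOc1cc(OCc2ccccc2)cc(OCc2ccccc2)c1 | intermediate
7 | 2-allyl-3,5-bis(benzyloxy)phenol | Oc1cc(OCc2ccccc2)cc(OCc2ccccc2)c1CC=C | intermediate
8 | 2-allyl-3,5-bis(benzyloxy)-6-bromophenol | Oc1c(Br)c(OCc2ccccc2)cc(OCc2ccccc2)c1CC=C | intermediate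
9 | 4β-[3-allyl-2,6-bis(benzyloxy)-5-bromo-4-hydroxyphenyl]-3,5,7,3',4'-penta-O-benzylepicatechin | c1c(OCc9ccccc9)cc(OCc9ccccc9)c4c1O[C@H](c3ccc(OCc9ccccc9)c(OCc9ccccc9)c3)[C@H](OCc9ccccc9)[C@H]4c3c(OCc9ccccc9)c(Br)c(O)c(CC=C)c3OCc9ccccc9 | intermediate
10 | 3,4-bis(benzyloxy)benzoic acid | OC(=O)c1ccc(OCc2ccccc2)c(OCc2ccccc2)c1 | starting material
11 | 3,4-bis(benzyloxy)benzoyl chloride | ClC(=O)c1ccc(OCc2ccccc2)c(OCc2ccccc2)c1 | intermediate (not isolated)
12 | 3,4-bis(benzyloxy)benzoate of phenol 9 | c1c(OCc9ccccc9)cc(OCc9ccccc9)c4c1O[C@H](c3ccc(OCc9ccccc9)c(OCc9ccccc9)c3)[C@H](OCc9ccccc9)[C@H]4c3c(OCc9ccccc9)c(Br)c(OC(=O)c7ccc(OCc9ccccc9)c(OCc9ccccc9)c7)c(CC=C)c3OCc9ccccc9 | intermediate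
13 | 2-oxoethyl aldehyde from 12 (key-step precursor, unit 3 with open ring C of unit 4) | c1c(OCc9ccccc9)cc(OCc9ccccc9)c4c1O[C@H](c3ccc(OCc9ccccc9)c(OCc9ccccc9)c3)[C@H](OCc9ccccc9)[C@H]4c3c(OCc9ccccc9)c(Br)c(OC(=O)c7ccc(OCc9ccccc9)c(OCc9ccccc9)c7)c(CC=O)c3OCc9ccccc9 | intermediate
14 | penta-O-benzylepicatechin-(4β→6)-[5,7-bis(benzyloxy)-2-(3,4-bis(benzyloxy)phenyl)-8-bromo-4H-chromene] (key-step product) | c1c(OCc9ccccc9)cc(OCc9ccccc9)c4c1O[C@H](c3ccc(OCc9ccccc9)c(OCc9ccccc9)c3)[C@H](OCc9ccccc9)[C@H]4c3c(OCc9ccccc9)c(Br)c4c(c3OCc9ccccc9)CC=C(c3ccc(OCc9ccccc9)c(OCc9ccccc9)c3)O4 | intermediate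
15 | C3-isopinocampheylboryl adduct of 14 (2S,3S, boron on C3) | c1c(OCc9ccccc9)cc(OCc9ccccc9)c4c1O[C@H](c3ccc(OCc9ccccc9)c(OCc9ccccc9)c3)[C@H](OCc9ccccc9)[C@H]4c3c(OCc9ccccc9)c(Br)c4c(c3OCc9ccccc9)C[C@H]([BH][C@@H]5C[C@@H]6C[C@@H](C6(C)C)[C@H]5C)[C@@H](c3ccc(OCc9ccccc9)c(OCc9ccccc9)c3)O4 | intermediate (not isolated)
16 | penta-O-benzylepicatechin-(4β→6)-8-bromo-5,7,3',4'-tetra-O-benzyl-(2R,3S)-catechin | c1c(OCc9ccccc9)cc(OCc9ccccc9)c4c1O[C@H](c3ccc(OCc9ccccc9)c(OCc9ccccc9)c3)[C@H](OCc9ccccc9)[C@H]4c3c(OCc9ccccc9)c(Br)c4c(c3OCc9ccccc9)C[C@H](O)[C@@H](c3ccc(OCc9ccccc9)c(OCc9ccccc9)c3)O4 | intermediate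
17 | penta-O-benzylepicatechin-(4β→6)-(2R)-8-bromo-5,7,3',4'-tetrakis(benzyloxy)flavan-3-one | c1c(OCc9ccccc9)cc(OCc9ccccc9)c4c1O[C@H](c3ccc(OCc9ccccc9)c(OCc9ccccc9)c3)[C@H](OCc9ccccc9)[C@H]4c3c(OCc9ccccc9)c(Br)c4c(c3OCc9ccccc9)CC(=O)[C@@H](c3ccc(OCc9ccccc9)c(OCc9ccccc9)c3)O4 | intermediate
18 | penta-O-benzylepicatechin-(4β→6)-8-bromo-5,7,3',4'-tetra-O-benzylepicatechin (units 3–4) | c1c(OCc9ccccc9)cc(OCc9ccccc9)c4c1O[C@H](c3ccc(OCc9ccccc9)c(OCc9ccccc9)c3)[C@H](OCc9ccccc9)[C@H]4c3c(OCc9ccccc9)c(Br)c4c(c3OCc9ccccc9)C[C@@H](O)[C@@H](c3ccc(OCc9ccccc9)c(OCc9ccccc9)c3)O4 | intermediate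
19 | 4-(benzyloxy)benzoic acid | OC(=O)c1ccc(OCc2ccccc2)cc1 | starting material
20 | 4-(benzyloxy)benzoyl chloride | ClC(=O)c1ccc(OCc2ccccc2)cc1 | intermediate (not isolated)
21 | 4-(benzyloxy)benzoate of phenol 9 | c1c(OCc9ccccc9)cc(OCc9ccccc9)c4c1O[C@H](c3ccc(OCc9ccccc9)c(OCc9ccccc9)c3)[C@H](OCc9ccccc9)[C@H]4c3c(OCc9ccccc9)c(Br)c(OC(=O)c7ccc(OCc9ccccc9)cc7)c(CC=C)c3OCc9ccccc9 | intermediate
22 | 2-oxoethyl aldehyde from 21 | c1c(OCc9ccccc9)cc(OCc9ccccc9)c4c1O[C@H](c3ccc(OCc9ccccc9)c(OCc9ccccc9)c3)[C@H](OCc9ccccc9)[C@H]4c3c(OCc9ccccc9)c(Br)c(OC(=O)c7ccc(OCc9ccccc9)cc7)c(CC=O)c3OCc9ccccc9 | intermediate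
23 | penta-O-benzylepicatechin-(4β→6)-[5,7-bis(benzyloxy)-2-(4-(benzyloxy)phenyl)-8-bromo-4H-chromene] | c1c(OCc9ccccc9)cc(OCc9ccccc9)c4c1O[C@H](c3ccc(OCc9ccccc9)c(OCc9ccccc9)c3)[C@H](OCc9ccccc9)[C@H]4c3c(OCc9ccccc9)c(Br)c4c(c3OCc9ccccc9)CC=C(c3ccc(OCc9ccccc9)cc3)O4 | intermediate
24 | C3-isopinocampheylboryl adduct of 23 (2S,3S, boron on C3) | c1c(OCc9ccccc9)cc(OCc9ccccc9)c4c1O[C@H](c3ccc(OCc9ccccc9)c(OCc9ccccc9)c3)[C@H](OCc9ccccc9)[C@H]4c3c(OCc9ccccc9)c(Br)c4c(c3OCc9ccccc9)C[C@H]([BH][C@@H]5C[C@@H]6C[C@@H](C6(C)C)[C@H]5C)[C@@H](c3ccc(OCc9ccccc9)cc3)O4 | intermediate (not isolated)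
25 | penta-O-benzylepicatechin-(4β→6)-8-bromo-5,7,4'-tri-O-benzyl-(2R,3S)-afzelechin | c1c(OCc9ccccc9)cc(OCc9ccccc9)c4c1O[C@H](c3ccc(OCc9ccccc9)c(OCc9ccccc9)c3)[C@H](OCc9ccccc9)[C@H]4c3c(OCc9ccccc9)c(Br)c4c(c3OCc9ccccc9)C[C@H](O)[C@@H](c3ccc(OCc9ccccc9)cc3)O4 | intermediate
26 | penta-O-benzylepicatechin-(4β→6)-(2R)-8-bromo-5,7,4'-tris(benzyloxy)flavan-3-one | c1c(OCc9ccccc9)cc(OCc9ccccc9)c4c1O[C@H](c3ccc(OCc9ccccc9)c(OCc9ccccc9)c3)[C@H](OCc9ccccc9)[C@H]4c3c(OCc9ccccc9)c(Br)c4c(c3OCc9ccccc9)CC(=O)[C@@H](c3ccc(OCc9ccccc9)cc3)O4 | intermediate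
27 | penta-O-benzylepicatechin-(4β→6)-8-bromo-5,7,4'-tri-O-benzylepiafzelechin (units 1–2) | c1c(OCc9ccccc9)cc(OCc9ccccc9)c4c1O[C@H](c3ccc(OCc9ccccc9)c(OCc9ccccc9)c3)[C@H](OCc9ccccc9)[C@H]4c3c(OCc9ccccc9)c(Br)c4c(c3OCc9ccccc9)C[C@@H](O)[C@@H](c3ccc(OCc9ccccc9)cc3)O4 | intermediate
28 | 8-bromo-penta-O-benzylepicatechin-(4β→6)-8-bromo-5,7,4'-tri-O-benzylepiafzelechin | Brc1c(OCc9ccccc9)cc(OCc9ccccc9)c4c1O[C@H](c3ccc(OCc9ccccc9)c(OCc9ccccc9)c3)[C@H](OCc9ccccc9)[C@H]4c3c(OCc9ccccc9)c(Br)c4c(c3OCc9ccccc9)C[C@@H](O)[C@@H](c3ccc(OCc9ccccc9)cc3)O4 | intermediate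
29 | 8-bromo-penta-O-benzylepicatechin-(4β→6)-8-bromo-5,7,4'-tri-O-benzyl-4β-(2-ethoxyethoxy)epiafzelechin | Brc1c(OCc9ccccc9)cc(OCc9ccccc9)c4c1O[C@H](c3ccc(OCc9ccccc9)c(OCc9ccccc9)c3)[C@H](OCc9ccccc9)[C@H]4c3c(OCc9ccccc9)c(Br)c4c(c3OCc9ccccc9)[C@H](OCCOCC)[C@@H](O)[C@@H](c3ccc(OCc9ccccc9)cc3)O4 | intermediate
30 | heptadeca-O-benzyl-tribromo tetramer (protected 31: C8 bromine on every unit except unit 3; free 3-hydroxyl on the epiafzelechin unit and on the terminal epicatechin unit) | c9ccccc9COc1ccc([C@H]2Oc3c(Br)c(OCc9ccccc9)c([C@H]4c5c(OCc9ccccc9)cc(OCc9ccccc9)c(Br)c5O[C@H](c5ccc(OCc9ccccc9)c(OCc9ccccc9)c5)[C@@H]4OCc9ccccc9)c(OCc9ccccc9)c3[C@H](c3c(OCc9ccccc9)cc(OCc9ccccc9)c4c3O[C@H](c3ccc(OCc9ccccc9)c(OCc9ccccc9)c3)[C@H](OCc9ccccc9)[C@H]4c3c(OCc9ccccc9)c(Br)c4c(c3OCc9ccccc9)C[C@@H](O)[C@@H](c3ccc(OCc9ccccc9)c(OCc9ccccc9)c3)O4)[C@H]2O)cc1 | intermediate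
31 | epicatechin-(4β→6)-epiafzelechin-(4β→8)-epicatechin-(4β→6)-epicatechin (CNP0103636.1) | Oc1ccc([C@H]2Oc3cc(O)c([C@H]4c5c(O)cc(O)cc5O[C@H](c5ccc(O)c(O)c5)[C@@H]4O)c(O)c3[C@H](c3c(O)cc(O)c4c3O[C@H](c3ccc(O)c(O)c3)[C@H](O)[C@H]4c3c(O)cc4c(c3O)C[C@@H](O)[C@@H](c3ccc(O)c(O)c3)O4)[C@H]2O)cc1 | target

## Step count and least certain steps

Total: 23 steps. Longest linear sequence: 14 steps (1, 2, 3, 7, 14, 15, 16, 17, 18, 19, 20, 21, 22, 23).

Step 10 (key step). The most likely failure is bimolecular reductive coupling of the aldehyde, or its plain reduction followed by acyl transfer from the phenol oxygen, because closure onto a hindered, electron-rich aryl ester is slow. The titanium and zinc chlorides at reflux may also hydrate the enol ether or ionise the C4–aryl bond; loss of bromine is less likely. The fallback gives up building ring C of unit 4. It sets out from 2, which NBS brominates at C8 to 8-bromo-5,7,3',4'-tetra-O-benzylepicatechin F1, a nucleophile whose only reactive ring A carbon is C6. Coupling of 4 with F1 under Me3SiOTf then gives the 4β→6 dimer directly, and the route is rejoined at 18.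

Step 16. The failure modes are those of step 10 on the 4-benzyloxybenzoate. The fallback sets out from 4 and needs purchased (−)-epiafzelechin F2. Its phenols are benzylated (BnBr, K2CO3) to 5,7,4'-tri-O-benzylepiafzelechin F3, NBS gives 8-bromo-5,7,4'-tri-O-benzylepiafzelechin F4, and coupling of 4 with F4 under Me3SiOTf at C6 rejoins the route at 27. The price is a scarce starting material.

Step 11 (and its repeat, step 17). Poor facial selectivity is the risk. The reagent is the only source of control, and the oxygen side of the enol ether is smaller than the CH2 of the carbocyclic models, so discrimination may erode. The fallback replaces reagent control by separation. From 14, BH3·SMe2 followed by NaOH/H2O2 gives 16 together with its (2S,3R) diastereomer F5. The two are diastereomers because of unit 3 and are separated by preparative HPLC; the route is rejoined at 16.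

Step 7. Self-condensation of 4 through its own C8 may outrun attack by the bromine-deactivated, doubly flanked carbon of 8. Acid-catalysed closure of the 2-allylphenol to a dihydrobenzofuran is a second risk. The fallback sets out from 4 and the more nucleophilic, unbrominated phenol 7 in large excess. The para adduct, 4β-[3-allyl-2,6-bis(benzyloxy)-4-hydroxyphenyl]-penta-O-benzylepicatechin F6, is separated from the ortho adduct. It is then brominated ortho to its free hydroxyl (NBS, i-Pr2NH, −78 °C), where the free phenol ring reacts before ring A of the flavan, and the route is rejoined at 9.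

Step 6. Bromination para to the hydroxyl, or bromoetherification of the allyl group, may compete, since every ring carbon is activated by three oxygens and the selectivity rests on hydrogen-bond delivery and sterics. The fallback sets out from 7. Iodoetherification (I2, NaHCO3, MeCN) ties O1 and the allyl group into 4,6-bis(benzyloxy)-2-(iodomethyl)-2,3-dihydrobenzofuran F7, a bicyclic ether whose carbon next to the ring oxygen corresponds to C8 of a 5,7-dibenzyloxyflavan. NBS brominates it there to give the 7-bromo compound F8, and Zn in AcOH/EtOH reopens the ring by reductive elimination, rejoining the route at 8.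

Step 22. Capture of the hindered C4 cation by a dimeric nucleophile may be slow, so that the cation is lost by elimination or attacks C6 of unit 3. The silyl triflate may also reionise the 4→6 bonds already present and scramble fragments. The fallback sets out from 29 and changes leaving group and activation mode. BnSH with BF3·OEt2 at −78 °C exchanges the 2-ethoxyethoxy group for sulfur to give the 4β-benzylthio dimer F9. AgBF4 in THF at 0 °C then activates F9 thiophilically in the presence of 18 under nearly neutral conditions, and the route is rejoined at 30.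

## Further compounds

F1 | step 10 | 8-bromo-5,7,3',4'-tetra-O-benzylepicatechin | Brc1c(OCc9ccccc9)cc(OCc9ccccc9)c4c1O[C@H](c3ccc(OCc9ccccc9)c(OCc9ccccc9)c3)[C@H](O)C4
F2 | step 16 | (−)-epiafzelechin (purchased) | O[C@@H]1Cc2c(O)cc(O)cc2O[C@@H]1c1ccc(O)cc1
F3 | step 16 | 5,7,4'-tri-O-benzylepiafzelechin | c1c(OCc9ccccc9)cc(OCc9ccccc9)c4c1O[C@H](c3ccc(OCc9ccccc9)cc3)[C@H](O)C4
F4 | step 16 | 8-bromo-5,7,4'-tri-O-benzylepiafzelechin | Brc1c(OCc9ccccc9)cc(OCc9ccccc9)c4c1O[C@H](c3ccc(OCc9ccccc9)cc3)[C@H](O)C4
F5 | step 11 | penta-O-benzylepicatechin-(4β→6)-8-bromo-5,7,3',4'-tetra-O-benzyl-(2S,3R)-catechin | c1c(OCc9ccccc9)cc(OCc9ccccc9)c4c1O[C@H](c3ccc(OCc9ccccc9)c(OCc9ccccc9)c3)[C@H](OCc9ccccc9)[C@H]4c3c(OCc9ccccc9)c(Br)c4c(c3OCc9ccccc9)C[C@@H](O)[C@H](c3ccc(OCc9ccccc9)c(OCc9ccccc9)c3)O4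
F6 | step 7 | 4β-[3-allyl-2,6-bis(benzyloxy)-4-hydroxyphenyl]-3,5,7,3',4'-penta-O-benzylepicatechin | c1c(OCc9ccccc9)cc(OCc9ccccc9)c4c1O[C@H](c3ccc(OCc9ccccc9)c(OCc9ccccc9)c3)[C@H](OCc9ccccc9)[C@H]4c3c(OCc9ccccc9)cc(O)c(CC=C)c3OCc9ccccc9
F7 | step 6 | 4,6-bis(benzyloxy)-2-(iodomethyl)-2,3-dihydrobenzofuran (racemic) | ICC1Cc2c(OCc3ccccc3)cc(OCc3ccccc3)cc2O1
F8 | step 6 | 4,6-bis(benzyloxy)-7-bromo-2-(iodomethyl)-2,3-dihydrobenzofuran (racemic) | ICC1Cc2c(OCc3ccccc3)cc(OCc3ccccc3)c(Br)c2O1
F9 | step 22 | 8-bromo-penta-O-benzylepicatechin-(4β→6)-8-bromo-5,7,4'-tri-O-benzyl-4β-(benzylthio)epiafzelechin | Brc1c(OCc9ccccc9)cc(OCc9ccccc9)c4c1O[C@H](c3ccc(OCc9ccccc9)c(OCc9ccccc9)c3)[C@H](OCc9ccccc9)[C@H]4c3c(OCc9ccccc9)c(Br)c4c(c3OCc9ccccc9)[C@H](SCc5ccccc5)[C@@H](O)[C@@H](c3ccc(OCc9ccccc9)cc3)O4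
A1 | alternative 1 | macrocyclic azelaoyl diester (O3 of unit 1 to O5 of unit 2) of the benzylated unit 1–unit 2 (4β→6) dimer | c9ccccc9COc1ccc([C@H]2Oc3cc(OCc9ccccc9)c([C@H]4c5c(OCc9ccccc9)cc(OCc9ccccc9)cc5O[C@H](c5ccc(OCc9ccccc9)c(OCc9ccccc9)c5)[C@@H]4OC(=O)CCCCCCCC(=O)O6)c6c3C[C@H]2O)cc1
A2 | alternative 2 | benzylated unit 1–unit 2–unit 3 trimer with a pinacol boronate on C3 of unit 2 | c9ccccc9COc1ccc([C@H]2Oc3cc(OCc9ccccc9)c([C@H]4c5c(OCc9ccccc9)cc(OCc9ccccc9)cc5O[C@H](c5ccc(OCc9ccccc9)c(OCc9ccccc9)c5)[C@@H]4OCc9ccccc9)c(OCc9ccccc9)c3[C@H](c3c(OCc9ccccc9)cc(OCc9ccccc9)c4c3O[C@H](c3ccc(OCc9ccccc9)c(OCc9ccccc9)c3)[C@H](OCc9ccccc9)C4)[C@H]2B4OC(C)(C)C(C)(C)O4)cc1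
A3 | alternative 3 | benzylated unit 1–unit 2–unit 3 trimer with a free 3-hydroxyl on unit 3 | c9ccccc9COc1ccc([C@H]2Oc3cc(OCc9ccccc9)c([C@H]4c5c(OCc9ccccc9)cc(OCc9ccccc9)cc5O[C@H](c5ccc(OCc9ccccc9)c(OCc9ccccc9)c5)[C@@H]4OCc9ccccc9)c(OCc9ccccc9)c3[C@H](c3c(OCc9ccccc9)cc(OCc9ccccc9)c4c3O[C@H](c3ccc(OCc9ccccc9)c(OCc9ccccc9)c3)[C@H](O)C4)[C@H]2OCc9ccccc9)cc1
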